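**Retrosynthetic overview**
1. Target 12 ⇒ aryl O–Si cleavage ⇒ diol 11 ⇒ both carbinol C–O bonds (C3, C5) drawn back to C–B bonds (oxidation with retention) ⇒ 1,3-bis(boronate) 10.
2. 10 ⇒ C3–C4 bond by lithiation–borylation: C3 is the sparteine-lithiated O-bearing carbon of primary benzoate 7, C4 is the CH2 on the primary boron of vicinal bis(boronate) 2.
3. 2 ⇒ undec-1-ene (1) by enantioselective diboration (sets C5 as a C–B centre); 7 ⇒ eugenol (3) by silylation, hydroboration–oxidation and Mitsunobu esterification.
4. Enabling feature: the C3(OH)–C4H2–C5(OH) triad of the tetradecane chain. Each carbinol carbon can be carried as a C–B carbon, so C4/C5 map onto the two carbons of a terminal alkene and C3 onto a primary alcohol carbon.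
5. Rings: none is formed; the only ring, the 4-hydroxy-3-methoxyphenyl ring, comes in with eugenol.

Key step: step 5

Remark: C3 and C5 pass through the key step as C–B centres and both oxidations go with retention; the descriptor change at the nonyl-bearing carbon (R in 2, S in 10–12) reflects CIP ranking only, and the ligand antipode in step 1 is chosen to give (R)-2.

Step 1
Reactants: 1 undec-1-ene
Product: 2 (R)-2,2'-(undecane-1,2-diyl)bis(4,4,5,5-tetramethyl-1,3,2-dioxaborolane)
Conditions: B2pin2, Pt(dba)3 (cat.), TADDOL-derived phenylphosphonite ligand (antipode giving (R)-2), THF, 60 °C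
Reagents that add atoms: bis(pinacolato)diboron, CC1(C)OB(OC1(C)C)B1OC(C)(C)C(C)(C)O1
Why: Pt(0)-catalysed enantioselective diboration of a monosubstituted alkene (B–B oxidative addition, face-selective alkene insertion, reductive elimination) adds both borons syn and sets the C–B stereocentre (later C5) by catalyst control.

Step 2
Reactants: 3 eugenol (4-allyl-2-methoxyphenol)
Product: 4 (4-allyl-2-methoxyphenoxy)triisopropylsilane
Conditions: TIPSCl, imidazole, DMF, rt
Reagents that add atoms: triisopropylsilyl chloride, CC(C)[Si](Cl)(C(C)C)C(C)C
Why: Standard silylation of a phenol; the bulky TIPS ether has no acidic C–H, shields the neighbouring ring position and should withstand sec-BuLi at −78 °C in step 5.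

Step 3
Reactants: 4 (4-allyl-2-methoxyphenoxy)triisopropylsilane
Product: 6 3-[3-methoxy-4-(triisopropylsilyloxy)phenyl]propan-1-ol, via B-alkyl-9-BBN adduct 5 (not isolated)
Conditions: 9-BBN, THF, 0 °C → rt; then NaBO3·4H2O, H2O, rt
Reagents that add atoms: 9-borabicyclo[3.3.1]nonane, B1C2CCCC1CCC2 (its atoms stay only in 5); sodium perborate, [Na+].[Na+].O[B-]1(O)OO[B-](O)(O)OO1
Why: Anti-Markovnikov hydroboration–oxidation, in which 9-BBN places boron on the terminal carbon and the mild perborate oxidation should leave the aryl silyl ether intact.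

Step 4
Reactants: 6 3-[3-methoxy-4-(triisopropylsilyloxy)phenyl]propan-1-ol
Product: 7 3-[3-methoxy-4-(triisopropylsilyloxy)phenyl]propyl 2,4,6-triisopropylbenzoate
Conditions: 2,4,6-triisopropylbenzoic acid, PPh3, DIAD, THF, 0 °C → rt
Reagents that add atoms: 2,4,6-triisopropylbenzoic acid, CC(C)c1cc(C(C)C)c(C(=O)O)c(C(C)C)c1
Why: Mitsunobu esterification of an unhindered primary alcohol installs the hindered benzoate, which serves as directing and leaving group in step 5 and whose carbonyl is shielded from sec-BuLi.

Step 5
Reactants: 7 3-[3-methoxy-4-(triisopropylsilyloxy)phenyl]propyl 2,4,6-triisopropylbenzoate; 2 (R)-2,2'-(undecane-1,2-diyl)bis(4,4,5,5-tetramethyl-1,3,2-dioxaborolane)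
Product: 10 2,2'-{(3R,5S)-1-[3-methoxy-4-(triisopropylsilyloxy)phenyl]tetradecane-3,5-diyl}bis(4,4,5,5-tetramethyl-1,3,2-dioxaborolane), via lithiated benzoate 8 (not isolated), via boronate complex 9 (not isolated)
Conditions: 7 (1.3 equiv), (−)-sparteine, sec-BuLi (slight deficit relative to 7), Et2O, −78 °C; then 2 (1.0 equiv), −78 °C; then reflux (35 °C); aq. NH4Cl
Reagents that add atoms: sec-butyllithium, CCC(C)[Li] (lithium only in 8 and 9; no atoms in 10)
Why: sec-BuLi/(−)-sparteine removes the pro-S hydrogen next to the benzoate oxygen of 7 (complex-induced α-oxy deprotonation) to give the configurationally stable carbenoid 8, which adds with retention to the less hindered primary boron of 2 to give boronate complex 9. On warming, the C4 methylene migrates from boron to C3 anti-periplanar to the departing triisopropylbenzoate (stereospecific 1,2-metallate rearrangement, inversion at C3), which forms the C3–C4 bond between two carbons that both react as nucleophiles (carbanion at C3, B-alkyl at C4). The closest known reaction type is the lithiation–borylation homologation of boronic esters, in its site-selective form on alkene-derived vicinal bis(boronic esters). No ring is closed. The new stereocentre C3 is set by the reagent, (−)-sparteine, through the retention–inversion sequence (3R in 10), independently of C5, which stays a spectator C–B centre. The step needs site selectivity between the two borons, secured by the steric difference between the primary CH2–B and the secondary CH–B of 2, and freedom from over-homologation and arene metalation, secured by the hindered secondary boronates of 10, the bulky aryl silyl ether and the deficit of sec-BuLi relative to 7.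

Step 6
Reactants: 10 2,2'-{(3R,5S)-1-[3-methoxy-4-(triisopropylsilyloxy)phenyl]tetradecane-3,5-diyl}bis(4,4,5,5-tetramethyl-1,3,2-dioxaborolane)
Product: 11 (3R,5S)-1-[3-methoxy-4-(triisopropylsilyloxy)phenyl]tetradecane-3,5-diol
Conditions: 30% H2O2, 2 M aq. NaOH, THF, 0 °C → rt
Reagents that add atoms: hydrogen peroxide, OO
Why: Oxidation of both C–B bonds by hydroperoxide (1,2-shift from boron to oxygen) goes with retention at C3 and C5, so the syn-1,3-diol follows directly from 10; stereochemical leakage from steps 1 and 5 should appear mainly as the anti-diol, to be removed here by chromatography.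

Step 7
Reactants: 11 (3R,5S)-1-[3-methoxy-4-(triisopropylsilyloxy)phenyl]tetradecane-3,5-diol
Product: 12 (3R,5S)-1-(4-hydroxy-3-methoxyphenyl)tetradecane-3,5-diol
Conditions: TBAF, AcOH (1:1), THF, 0 °C → rt
Reagents that add atoms: none
Why: Fluoride-induced cleavage of the aryl silyl ether (Si–F bond formation) under acetic acid buffering, which keeps the electron-rich phenol protonated and leaves the two secondary alcohols untouched.

**Compound list**
1 | undec-1-ene | C=CCCCCCCCCC | starting material
2 | (R)-2,2'-(undecane-1,2-diyl)bis(4,4,5,5-tetramethyl-1,3,2-dioxaborolane) | CCCCCCCCC[C@H](B1OC(C)(C)C(C)(C)O1)CB1OC(C)(C)C(C)(C)O1 | intermediate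
3 | eugenol (4-allyl-2-methoxyphenol) | C=CCc1ccc(O)c(OC)c1 | starting material
4 | (4-allyl-2-methoxyphenoxy)triisopropylsilane | C=CCc1ccc(O[Si](C(C)C)(C(C)C)C(C)C)c(OC)c1 | intermediate
5 | 9-{3-[3-methoxy-4-(triisopropylsilyloxy)phenyl]propyl}-9-borabicyclo[3.3.1]nonane (formed in the flask, not isolated) | COc1cc(CCCB2C3CCCC2CCC3)ccc1O[Si](C(C)C)(C(C)C)C(C)C | intermediate
6 | 3-[3-methoxy-4-(triisopropylsilyloxy)phenyl]propan-1-ol | OCCCc1ccc(O[Si](C(C)C)(C(C)C)C(C)C)c(OC)c1 | intermediate
7 | 3-[3-methoxy-4-(triisopropylsilyloxy)phenyl]propyl 2,4,6-triisopropylbenzoate | CC(C)c1cc(C(C)C)c(C(=O)OCCCc2ccc(O[Si](C(C)C)(C(C)C)C(C)C)c(OC)c2)c(C(C)C)c1 | intermediate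
8 | (S)-1-lithio-3-[3-methoxy-4-(triisopropylsilyloxy)phenyl]propyl 2,4,6-triisopropylbenzoate, as its (−)-sparteine complex (formed in the flask, not isolated; sparteine omitted from the SMILES) | [Li][C@H](OC(=O)c1c(C(C)C)cc(C(C)C)cc1C(C)C)CCc1ccc(O[Si](C(C)C)(C(C)C)C(C)C)c(OC)c1 | intermediate
9 | lithium boronate complex of the primary boron of 2 with carbenoid 8: the borate boron carries pinacolate, the (R)-2-(pinacolboryl)undecyl group and the (S)-1-(2,4,6-triisopropylbenzoyloxy)-3-arylpropyl group (formed in the flask, not isolated) | [Li+].CCCCCCCCC[C@H](B1OC(C)(C)C(C)(C)O1)C[B-]1(OC(C)(C)C(C)(C)O1)[C@H](OC(=O)c1c(C(C)C)cc(C(C)C)cc1C(C)C)CCc1ccc(O[Si](C(C)C)(C(C)C)C(C)C)c(OC)c1 | intermediate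
10 | 2,2'-{(3R,5S)-1-[3-methoxy-4-(triisopropylsilyloxy)phenyl]tetradecane-3,5-diyl}bis(4,4,5,5-tetramethyl-1,3,2-dioxaborolane) | CCCCCCCCC[C@H](B1OC(C)(C)C(C)(C)O1)C[C@H](B1OC(C)(C)C(C)(C)O1)CCc1ccc(O[Si](C(C)C)(C(C)C)C(C)C)c(OC)c1 | intermediate
11 | (3R,5S)-1-[3-methoxy-4-(triisopropylsilyloxy)phenyl]tetradecane-3,5-diol | CCCCCCCCC[C@H](O)C[C@H](O)CCc1ccc(O[Si](C(C)C)(C(C)C)C(C)C)c(OC)c1 | intermediate
12 | (3R,5S)-1-(4-hydroxy-3-methoxyphenyl)tetradecane-3,5-diol (syn-diol) | CCCCCCCCC[C@H](O)C[C@H](O)CCc1ccc(O)c(OC)c1 | target

**Totals**
Total step count: 7. Longest linear sequence: 6 (steps 2, 3, 4, 5, 6, 7 from eugenol).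

**Steps most likely to fail**

Step 5. The carbenoid may add to both borons of 2 with insufficient discrimination, or the 1,2-migration may be slow relative to decay of the boronate complex. Incomplete discrimination of the enantiotopic hydrogens in the deprotonation would leak into the anti series, and competing metalation of the arene would consume the organolithium. The fallback makes the same C3–C4 bond in the normal polarity and sets the second centre by directed reduction; it sets out from 6 and comes back at 11. Oxidation of 6 (Dess–Martin periodinane, NaHCO3, CH2Cl2) should give 3-[3-methoxy-4-(triisopropylsilyloxy)phenyl]propanal F1. The kinetic enol diisopinocampheylborinate of commercial undecan-2-one (Ipc2BCl antipode chosen for the 3R carbinol, Et3N, Et2O, −78 °C) should add to F1 in a boron aldol reaction to give (R)-3-hydroxy-1-[3-methoxy-4-(triisopropylsilyloxy)phenyl]tetradecan-5-one F2. A Narasaka–Prasad reduction of F2 (Et2BOMe, NaBH4, THF/MeOH, −78 °C) should deliver hydride through the six-membered boron chelate and give 11. The enantioselectivity of this aldol class for methyl ketones is expected to be lower than that of the main route, so material from this path would need enantiomeric enrichment before step 7.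

Step 1. Enantiofacial discrimination in the alkene insertion may be incomplete, or the Pt(0) catalyst may be deactivated by traces of oxygen; either would later show up as anti-diol. The fallback builds the two C–B bonds one at a time and sets the centre in a separate copper–boron addition; it sets out from 1 and comes back at 2. Cross-metathesis of 1 with vinylboronic acid pinacol ester (second-generation Ru–NHC benzylidene catalyst, CH2Cl2, 40 °C) should give (E)-4,4,5,5-tetramethyl-2-(undec-1-en-1-yl)-1,3,2-dioxaborolane F3. Enantioselective copper-catalysed protoboration of F3 (CuCl, chiral NHC ligand, NaOt-Bu, B2pin2, MeOH, THF) should place the second boron on C2, with copper α to the first boron, and after protonation give 2.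

Step 6. Oxidation of the more hindered C–B bond may be incomplete and the aryl silyl ether may be partly lost under basic peroxide, giving a mixture from which the minor anti-diastereomer is not cleanly removed. Desilylated material would still converge on 12 in step 7, but purification at the diol stage would suffer. The fallback purifies through a temporary 1,3-dioxane ring; it sets out from 10 and comes back at 11. Oxidation with sodium perborate (THF/H2O, rt), which should spare the silyl ether, is followed by treatment of the crude diol with 2,2-dimethoxypropane and PPTS in CH2Cl2. This should give (4R,6S)-4-{2-[3-methoxy-4-(triisopropylsilyloxy)phenyl]ethyl}-2,2-dimethyl-6-nonyl-1,3-dioxane F4. The syn acetonide (chair) should separate from the anti acetonide (twist-boat) on silica, and its relative configuration can be checked from the acetonide 13C shifts. Aqueous acetic acid in THF should then release 11.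

**Further compounds**
F1 | step 5 | 3-[3-methoxy-4-(triisopropylsilyloxy)phenyl]propanal | O=CCCc1ccc(O[Si](C(C)C)(C(C)C)C(C)C)c(OC)c1
F2 | step 5 | (R)-3-hydroxy-1-[3-methoxy-4-(triisopropylsilyloxy)phenyl]tetradecan-5-one | CCCCCCCCCC(=O)C[C@H](O)CCc1ccc(O[Si](C(C)C)(C(C)C)C(C)C)c(OC)c1
F3 | step 1 | (E)-4,4,5,5-tetramethyl-2-(undec-1-en-1-yl)-1,3,2-dioxaborolane | CCCCCCCCC/C=C/B1OC(C)(C)C(C)(C)O1
F4 | step 6 | (4R,6S)-4-{2-[3-methoxy-4-(triisopropylsilyloxy)phenyl]ethyl}-2,2-dimethyl-6-nonyl-1,3-dioxane | CCCCCCCCC[C@H]1C[C@@H](CCc2ccc(O[Si](C(C)C)(C(C)C)C(C)C)c(OC)c2)OC(C)(C)O1
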